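The cyclohexene ring is read as a dearomatised bromobenzene. The cis C5–O/C6–O pair directly beside the substituted alkene carbon C1 is the imprint of an ortho,meta arene cis-dihydrodiol. Toluene dioxygenase therefore creates both C–O bonds, both stereocentres and the absolute configuration in one operation, and it leaves a C1=C2–C3=C4 diene. The precursor is the flat, achiral, purchased arene itself. Its bromine orients the substrate in the enzyme, later shields C1=C2 from the peracid, and is finally exchanged for C7. Anti epoxidation and allylic hydrolysis then set C4 and C3. A conformation-locking disiloxane on O3/O4 prepares the O7/O5-selective benzoylation.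

Key step: step 1

Numbering used throughout: C1 is the alkene carbon bearing C7 (bromine before step 6), C2 is the alkene CH, and C3–C6 are the four oxygenated ring carbons. β is the face carrying O5 and O6; α is the opposite face.

Remark on configuration: the target is (3S,4R,5R,6R), with O3, O5 and O6 β and O4 α. The (1S,2S)-diol made by the wild-type dioxygenase maps onto C5/C6 with the correct absolute sense. The S-to-R descriptor changes at these centres along the route come only from changes in CIP priority.

Assumption: the recombinant strain E. coli JM109 (pDTG601) is at hand as a laboratory strain; all other materials are purchased.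

Step 1
Reactants: 1 bromobenzene
Product: 2 (1S,2S)-3-bromocyclohexa-3,5-diene-1,2-diol
Conditions: E. coli JM109 (pDTG601) whole cells, IPTG induction, air sparge, glucose feed (terminal reductant via NADH), mineral salts medium, pH 7, 30 °C; centrifugation, EtOAc extraction
Reagents that add atoms: dioxygen, SMILES O=O
Why: The Rieske-type non-haem iron oxygenase takes two electrons from NADH through its reductase and ferredoxin partners, binds O2 side-on at the divalent iron centre and, through an iron-bound peroxide, passes both oxygen atoms to the neighbouring ring carbons C5 and C6 from one face. The closest known reaction type is the microbial cis-dihydroxylation of halobenzenes, the dearomatising counterpart of an OsO4 syn-dihydroxylation. No ring is closed; the six-membered ring is kept and only loses its aromaticity. C5 and C6 are set together: their cis relation follows from delivery of both atoms of one O2 molecule by a single metal centre, and their absolute sense follows from the chiral pocket, which holds the arene with bromine in the niche for the larger substituent. The step needs regioselectivity for the ortho,meta bond over the meta,para and ipso,ortho bonds as well as enantioface selectivity, and both are secured by the size of the bromine, which leaves one productive binding orientation. Over-oxidation to the catechol is excluded because the host carries the dioxygenase genes without the diol dehydrogenase.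

Step 2
Reactants: 2 (1S,2S)-3-bromocyclohexa-3,5-diene-1,2-diol
Product: 3 (3aS,7aS)-4-bromo-2,2-dimethyl-3a,7a-dihydro-1,3-benzodioxole
Conditions: 2,2-dimethoxypropane, p-TsOH·H2O (cat), CH2Cl2, 0 °C to rt; Et3N quench; used at once (the diene dimerises on standing)
Reagents that add atoms: 2,2-dimethoxypropane, SMILES COC(C)(C)OC
Why: Acid-catalysed transketalisation (acetonide formation) ties the syn C5/C6 diol into a cis-fused dioxolane without breaking either C–O bond, which stops dehydrative rearomatisation and creates the shielded β face that steers step 3.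

Step 3
Reactants: 3 (3aS,7aS)-4-bromo-2,2-dimethyl-3a,7a-dihydro-1,3-benzodioxole
Product: 4 (3aS,5aR,6aR,6bS)-4-bromo-2,2-dimethyl-3a,5a,6a,6b-tetrahydrooxireno[2,3-e][1,3]benzodioxole (3α,4α-epoxide)
Conditions: mCPBA (1.1 equiv), CH2Cl2, 0 °C to rt
Reagents that add atoms: mCPBA (3-chloroperoxybenzoic acid), SMILES OOC(=O)c1cccc(Cl)c1
Why: Prilezhaev epoxidation is electrophilic, so the peracid takes the electron-richer C3=C4 alkene instead of the bromine-deactivated C1=C2 alkene and approaches from the α face away from the dioxolane, setting C3–O and C4–O both α (anti to O5/O6).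

Step 4
Reactants: 4 3α,4α-epoxide
Product: 5 (3aS,4R,5S,7aS)-7-bromo-2,2-dimethyl-3a,4,5,7a-tetrahydro-1,3-benzodioxole-4,5-diol (3β-OH, 4α-OH)
Conditions: 10% aq KOH, DMSO, 90 °C
Reagents that add atoms: water (delivered as hydroxide), SMILES O
Why: Base-mediated SN2 opening of a vinyl epoxide: hydroxide enters at the allylically activated C3, which is also remote from the dioxolane, from the β face with inversion in a trans-diaxial (Fürst–Plattner) sense, so that C3 becomes β-OH while the retained C4–O bond stays α and the 3,4-trans, 4,5-trans, 5,6-cis array is complete.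

Step 5
Reactants: 5 bromo trans-diol acetonide
Product: 6 3,4-O-(1,1,3,3-tetraisopropyldisiloxane-1,3-diyl) derivative of 5 (ring descriptors 3S,4S,5R,6S)
Conditions: TIPDSCl2 (1.05 equiv), imidazole (4 equiv), DMF, 0 °C to rt
Reagents that add atoms: 1,3-dichloro-1,1,3,3-tetraisopropyldisiloxane (TIPDSCl2), SMILES CC(C)[Si](Cl)(C(C)C)O[Si](Cl)(C(C)C)C(C)C
Why: Silyl ether formation with a bifunctional chlorosilane closes a seven-membered disiloxane across the trans-diequatorial O3/O4 pair, as is well known for trans-vicinal diols of pyranosides and inositols, masks both hydroxyls in one step, resists acid better than two separate tert-butyldimethylsilyl ethers and freezes the half-chair in which O5 is equatorial and O6 pseudoaxial, with no stereocentre touched.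

Step 6
Reactants: 6 disiloxane-protected vinyl bromide; 7 tributyl(hydroxymethyl)stannane
Product: 8 C1-hydroxymethyl analogue of 6 (allylic alcohol; 3S,4S,5R,6R)
Conditions: 7 (1.5 equiv), Pd(PPh3)4 (10 mol %), toluene, degassed, 100 °C
Reagents that add atoms: tributyl(hydroxymethyl)stannane (7), SMILES CCCC[Sn](CCCC)(CCCC)CO
Why: Migita–Kosugi–Stille hydroxymethylation: zerovalent palladium inserts into the C1–Br bond, the oxygen-activated CH2OH group migrates from tin in preference to butyl and reductive elimination forms C1–C7, while silyl ether, ketal and all four stereocentres are spectators under these neutral conditions.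

Step 7
Reactants: 8 allylic alcohol acetonide
Product: 9 3,4-O-disiloxane-protected triol (O5-H, O6-H and O7-H free; 3S,4S,5R,6R)
Conditions: TFA/H2O (9:1), CH2Cl2, 0 °C; aq NaHCO3 quench
Reagents that add atoms: none
Why: Acid-catalysed ketal hydrolysis proceeds through a stabilised tertiary oxocarbenium ion and is therefore much faster than protolysis of the hindered bis-secondary diisopropylsilyl ether linkages, and since only the ketal C–O bonds are cleaved the configurations at C5 and C6 are retained.

Step 8
Reactants: 9 triol; 10 benzoyl chloride
Product: 12 O5,O7-dibenzoate of 9 (O6-H free; 3S,4S,5R,6R), via O7-monobenzoate 11 (not isolated)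
Conditions: 10 (2.1 equiv, slow addition), pyridine/CH2Cl2, −40 to −10 °C
Reagents that add atoms: benzoyl chloride (10), SMILES O=C(Cl)c1ccccc1
Why: Kinetically controlled regioselective acylation: the primary allylic O7 reacts first and the equatorial O5 second, whereas O6 is pseudoaxial and squeezed between C5 and the substituted alkene carbon C1, the same reactivity order that leaves the axial 4-OH of galactopyranosides free in low-temperature benzoylation, and no stereocentre is affected.

Step 9
Reactants: 12 O5,O7-dibenzoate
Product: 13 [(3S,4R,5R,6R)-5-(benzoyloxy)-3,4,6-trihydroxycyclohex-1-en-1-yl]methyl benzoate (target)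
Conditions: HF·pyridine, pyridine/THF, 0 °C to rt (plastic vessel)
Reagents that add atoms: none
Why: Fluoride-driven desilylation relies on the strength of the Si–F bond to cleave both Si–O bonds, and the weakly acidic pyridine-buffered medium generates no alkoxide, so that ester cleavage and benzoyl migration from O5 or O7 to neighbouring hydroxyls are suppressed and all C–O stereocentres persist.

Compound list
1 | bromobenzene | Brc1ccccc1 | starting material
2 | (1S,2S)-3-bromocyclohexa-3,5-diene-1,2-diol | BrC1=CC=C[C@H](O)[C@@H]1O | intermediate
3 | (3aS,7aS)-4-bromo-2,2-dimethyl-3a,7a-dihydro-1,3-benzodioxole | BrC1=CC=C[C@@H]2OC(C)(C)O[C@H]12 | intermediate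
4 | (3aS,5aR,6aR,6bS)-4-bromo-2,2-dimethyl-3a,5a,6a,6b-tetrahydrooxireno[2,3-e][1,3]benzodioxole | BrC1=C[C@H]2O[C@H]2[C@@H]3OC(C)(C)O[C@H]13 | intermediate
5 | (3aS,4R,5S,7aS)-7-bromo-2,2-dimethyl-3a,4,5,7a-tetrahydro-1,3-benzodioxole-4,5-diol | BrC1=C[C@H](O)[C@@H](O)[C@@H]2OC(C)(C)O[C@H]12 | intermediate
6 | 3,4-O-(1,1,3,3-tetraisopropyldisiloxane-1,3-diyl) derivative of 5 (3S,4S,5R,6S) | BrC1=C[C@H](O[Si]2(C(C)C)C(C)C)[C@@H](O[Si](O2)(C(C)C)C(C)C)[C@@H]3OC(C)(C)O[C@H]13 | intermediate
7 | tributyl(hydroxymethyl)stannane | CCCC[Sn](CCCC)(CCCC)CO | starting material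
8 | C1-hydroxymethyl analogue of 6 (3S,4S,5R,6R) | OCC1=C[C@H](O[Si]2(C(C)C)C(C)C)[C@@H](O[Si](O2)(C(C)C)C(C)C)[C@@H]3OC(C)(C)O[C@H]13 | intermediate
9 | 3,4-O-disiloxane-protected triol, O5-H, O6-H and O7-H free (3S,4S,5R,6R) | OCC1=C[C@H](O[Si]2(C(C)C)C(C)C)[C@@H](O[Si](O2)(C(C)C)C(C)C)[C@H](O)[C@@H]1O | intermediate
10 | benzoyl chloride | O=C(Cl)c1ccccc1 | starting material
11 | O7-monobenzoate of 9 (3S,4S,5R,6R) | O=C(OCC1=C[C@H](O[Si]2(C(C)C)C(C)C)[C@@H](O[Si](O2)(C(C)C)C(C)C)[C@H](O)[C@@H]1O)c1ccccc1 | intermediate
12 | O5,O7-dibenzoate of 9, O6-H free (3S,4S,5R,6R) | O=C(OCC1=C[C@H](O[Si]2(C(C)C)C(C)C)[C@@H](O[Si](O2)(C(C)C)C(C)C)[C@H](OC(=O)c2ccccc2)[C@@H]1O)c1ccccc1 | intermediate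
13 | [(3S,4R,5R,6R)-5-(benzoyloxy)-3,4,6-trihydroxycyclohex-1-en-1-yl]methyl benzoate | O=C(OCC1=C[C@H](O)[C@@H](O)[C@H](OC(=O)c2ccccc2)[C@@H]1O)c1ccccc1 | target

Total step count: 9
Longest linear sequence: 9 steps (1 to 13)

Steps most likely to fail

Risk 1, step 8. The acylation may fail to distinguish O5 from O6. This could show up as attack at the wrong secondary hydroxyl, triple acylation, or a base-induced shift of the benzoyl group after it has been placed.
- The fallback replaces kinetic discrimination by a temporary tether and sets out from 9.
- tBu2Si(OTf)2 and pyridine in CH2Cl2 at −40 to 0 °C should bridge the 1,3-related O6 and O7 as a six-membered silylene. This is the behaviour known for the axial 4-OH/6-OH pair of galactopyranosides. The product is the O6,O7-di-tert-butylsilylene alcohol F1.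
- Its only free hydroxyl, O5, is benzoylated with 10, pyridine and DMAP to give the silylene O5-benzoate F2.
- HF·pyridine in THF removes both silicon groups at once to give the O5-monobenzoate tetraol F3.
- One equivalent of 10 with 2,4,6-collidine in CH2Cl2 at −78 to −40 °C acylates the primary allylic O7 ahead of the three secondary hydroxyls. The fallback comes back to the route at 13.

Risk 2, step 6. The coupling may stall because oxidative addition and transmetalation are slow at a vinyl bromide flanked by the C6 ketal oxygen. Material may also be lost through butyl transfer, protodebromination and thermal decay of the stannane.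
- The fallback builds C7 at the ester oxidation level without tin and sets out from 6.
- Carbonylation with CO (1 atm), MeOH, Et3N and PdCl2(PPh3)2 in DMF at 70 °C should give the methyl cyclohexenecarboxylate F4.
- iBu2AlH (2.2 equiv) in CH2Cl2 at −78 °C reduces the conjugated ester in 1,2-fashion to the allylic alcohol. The fallback comes back to the route at 8.

Risk 3, step 7. The acid may erode the disiloxane by partial Si–O hydrolysis and opening of the seven-membered ring. It may also ionise allylic C–O bonds before the ketal is fully hydrolysed.
- The fallback drops silicon altogether, hands the site selection to a catalyst, and sets out from 5.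
- Stille hydroxymethylation of unprotected 5 with 7 and Pd(PPh3)4 in dioxane at 100 °C should give the acetonide triol F5.
- One equivalent of 10 with 2,4,6-collidine in CH2Cl2 at −78 to −40 °C benzoylates the primary O7 to give the acetonide O7-benzoate F6.
- AcOH/H2O (4:1) at 50 °C, now with nothing else acid-labile present, frees the O7-benzoate tetraol F7.
- The last operation is a borinic-acid-catalysed acylation: Ph2BOCH2CH2NH2 (10 mol %), 10 (1.1 equiv), iPr2NEt, MeCN, rt. The catalyst binds the only cis-1,2-diol (O5/O6) as a tetracoordinate borinate and activates its equatorial oxygen O5. The fallback comes back to the route at 13.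

Further compounds
F1 | step 8 | O6,O7-di-tert-butylsilylene alcohol: O6,O7-(di-tert-butylsilanediyl) derivative of 9, O5-H free (3S,4S,5R,6R) | CC(C)(C)[Si]1(OCC2=C[C@H](O[Si]3(C(C)C)C(C)C)[C@@H](O[Si](O3)(C(C)C)C(C)C)[C@H](O)[C@@H]2O1)C(C)(C)C
F2 | step 8 | silylene O5-benzoate: O5-benzoate of F1 (3S,4S,5R,6R) | CC(C)(C)[Si]1(OCC2=C[C@H](O[Si]3(C(C)C)C(C)C)[C@@H](O[Si](O3)(C(C)C)C(C)C)[C@H](OC(=O)c4ccccc4)[C@@H]2O1)C(C)(C)C
F3 | step 8 | O5-monobenzoate tetraol: (1R,2R,5S,6R)-2,5,6-trihydroxy-3-(hydroxymethyl)cyclohex-3-en-1-yl benzoate (ring descriptors 3S,4R,5R,6R) | OCC1=C[C@H](O)[C@@H](O)[C@H](OC(=O)c2ccccc2)[C@@H]1O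
F4 | step 6 | methyl cyclohexenecarboxylate: C1-methoxycarbonyl analogue of 6 (3S,4S,5R,6R) | COC(=O)C1=C[C@H](O[Si]2(C(C)C)C(C)C)[C@@H](O[Si](O2)(C(C)C)C(C)C)[C@@H]3OC(C)(C)O[C@H]13
F5 | step 7 | acetonide triol: C1-hydroxymethyl analogue of 5 (3S,4R,5S,6R) | OCC1=C[C@H](O)[C@@H](O)[C@@H]2OC(C)(C)O[C@H]12
F6 | step 7 | acetonide O7-benzoate: O7-benzoate of F5 (3S,4R,5S,6R) | O=C(OCC1=C[C@H](O)[C@@H](O)[C@@H]2OC(C)(C)O[C@H]12)c1ccccc1
F7 | step 7 | O7-benzoate tetraol: [(3S,4R,5R,6R)-3,4,5,6-tetrahydroxycyclohex-1-en-1-yl]methyl benzoate | O=C(OCC1=C[C@H](O)[C@@H](O)[C@H](O)[C@@H]1O)c1ccccc1
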